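**Strategy**

Everything rests on disconnecting the O1–C7a aryl ether bond of the dihydrofuran (ring B). Because C7a sits ortho to the C7 aroyl ketone on ring A, it is carried as a C–F carbon: fluorine first directs two ortho-metalations, which attach the hydroxyalkyl chain at C3a and the aroyl group at C7, and is then displaced by the C2 alkoxide in an intramolecular SNAr that closes ring B in one operation, with the epoxide-derived C2 configuration intact. The precursor is a 2-fluoro-4,6-dimethoxybenzophenone carrying a free (S)-secondary alcohol on the C3a side chain and an acetal-capped tertiary carbinol. The C5 side chain, drawn from (R)-limonene, is attached afterwards by Negishi coupling.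

Key step: step 12

Remark: atom numbers are those of the 2,3-dihydrobenzofuran (ring A = its benzene ring, ring B = its dihydrofuran ring, ring C = the 3-hydroxyphenyl ring); the (R,R)-cobalt salen catalyst is assumed to leave the (S)-epoxide, as it does for terminal epoxides whose substituent outranks the ring CH2, and this should be confirmed on 15 before material is committed.

**Route**

Step 1
Reactants: 1 2-methylbut-3-en-2-ol
Product: 2 3-(methoxymethoxy)-3-methylbut-1-ene
Conditions: MOMCl, i-Pr2NEt, Bu4NI (cat.), CH2Cl2, 0 °C → 40 °C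
Reagents that add atoms: chloromethyl methyl ether, COCCl
Why: O-alkylation of the tertiary allylic alcohol with the α-chloro ether (MOM protection) is standard, and an acetal is chosen for this oxygen because, unlike a silyl group, it cannot shift to a neighbouring alkoxide during the later base-mediated ring closure.

Step 2
Reactants: 2 3-(methoxymethoxy)-3-methylbut-1-ene
Product: 3 rac-2-[2-(methoxymethoxy)propan-2-yl]oxirane
Conditions: mCPBA, NaHCO3, CH2Cl2, 0 °C → rt
Reagents that add atoms: 3-chloroperoxybenzoic acid, O=C(OO)c1cccc(Cl)c1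
Why: Prilezhaev epoxidation of the only alkene should be slow for a monosubstituted olefin but clean, with bicarbonate protecting the acetal from 3-chlorobenzoic acid; the epoxide is racemic at this point.

Step 3
Reactants: 3 rac-2-[2-(methoxymethoxy)propan-2-yl]oxirane
Product: 4 (S)-2-[2-(methoxymethoxy)propan-2-yl]oxirane
Conditions: (R,R)-(salen)Co(OAc) (1–2 mol%; trivalent cobalt; salen = N,N′-bis(3,5-di-tert-butylsalicylidene)cyclohexane-1,2-diamine dianion), H2O (0.55 equiv), THF, 0 °C → rt; distillation
Reagents that add atoms: none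
Why: In this hydrolytic kinetic resolution the chiral cobalt salen catalyst should hydrolyse the (R)-epoxide much faster, so the (S)-epoxide is left and distilled from the diol; this sets the stereocentre that becomes C2 of the target.

Step 4
Reactants: 5 3-hydroxybenzaldehyde
Product: 6 3-(methoxymethoxy)benzaldehyde
Conditions: MOMCl, i-Pr2NEt, CH2Cl2, 0 °C → rt
Reagents that add atoms: chloromethyl methyl ether, COCCl
Why: Standard MOM protection of a phenol masks the acidic ring C hydroxyl before the organolithium addition.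

Step 5
Reactants: 7 (4R)-limonene 1,2-oxide (commercial cis/trans mixture)
Product: 8 (R)-6-oxo-3-(prop-1-en-2-yl)heptanal
Conditions: H5IO6, THF/H2O, 0 °C → rt
Reagents that add atoms: water, O
Why: Acid-mediated epoxide hydrolysis followed in the same pot by Malaprade glycol cleavage opens the ring between the two epoxide carbons, while the isopropenyl group and the remote stereocentre (the future side-chain centre) are not touched.

Step 6
Reactants: 8 (R)-6-oxo-3-(prop-1-en-2-yl)heptanal
Product: 9 (R)-6-oxo-3-(prop-1-en-2-yl)heptanoic acid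
Conditions: NaClO2, NaH2PO4, 2-methylbut-2-ene, t-BuOH/H2O, 0 °C → rt
Reagents that add atoms: sodium chlorite, [Na+].[O-]Cl=O
Why: Pinnick oxidation converts the aldehyde chemoselectively, the ketone being inert and the scavenger alkene intercepting HOCl before it can reach the isopropenyl group.

Step 7
Reactants: 9 (R)-6-oxo-3-(prop-1-en-2-yl)heptanoic acid
Product: 10 (R)-6-methyl-3-(prop-1-en-2-yl)hept-6-enoic acid
Conditions: Ph3PCH3Br (3.2 equiv), KOt-Bu (3.0 equiv), THF, 0 °C → rt; aq. HCl
Reagents that add atoms: methyltriphenylphosphonium bromide, C[P+](c1ccccc1)(c1ccccc1)c1ccccc1.[Br-]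
Why: Wittig methylenation of the methyl ketone, with excess ylide to cover the carboxylic acid proton, should be uneventful because the stereocentre is α to neither carbonyl and cannot epimerise.

Step 8
Reactants: 10 (R)-6-methyl-3-(prop-1-en-2-yl)hept-6-enoic acid
Product: 12 (S)-3-(iodomethyl)-2,6-dimethylhepta-1,6-diene, via Barton ester 11 (not isolated)
Conditions: N-hydroxypyridine-2-thione, DCC, DMAP (cat.), CH2Cl2, 0 °C, dark; then CHI3, hν (tungsten lamp), rt
Reagents that add atoms: iodoform, IC(I)I
Why: In this Barton decarboxylative iodination the thiohydroxamate ester fragments to a primary radical that should abstract iodine from iodoform far faster than a 5-methylhex-5-enyl radical cyclises; the neighbouring stereocentre is not involved and becomes (S) only because CH2I outranks isopropenyl.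

Step 9
Reactants: 13 1-fluoro-3,5-dimethoxybenzene; 4 (S)-2-[2-(methoxymethoxy)propan-2-yl]oxirane
Product: 15 (S)-1-(2-fluoro-4,6-dimethoxyphenyl)-3-(methoxymethoxy)-3-methylbutan-2-ol, via (2-fluoro-4,6-dimethoxyphenyl)lithium 14 (not isolated)
Conditions: 13 (1.5 equiv), n-BuLi, THF, −78 °C; then 4, BF3·OEt2, −78 °C
Reagents that add atoms: none
Why: Directed ortho-metalation should occur at the C–H flanked by F and OMe, the kinetically most acidic site (a 3-fluoroanisole-type position metalates at −78 °C whereas a position between two methoxy groups does not), and BF3-promoted SN2 opening of the epoxide at its CH2 terminus then proceeds below the temperature at which LiF is lost, leaving the C–O stereocentre untouched.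

Step 10
Reactants: 15 (S)-1-(2-fluoro-4,6-dimethoxyphenyl)-3-(methoxymethoxy)-3-methylbutan-2-ol; 6 3-(methoxymethoxy)benzaldehyde
Product: 17 (2S)-1-(2-fluoro-3-{hydroxy[3-(methoxymethoxy)phenyl]methyl}-4,6-dimethoxyphenyl)-3-(methoxymethoxy)-3-methylbutan-2-ol (carbinol epimers), via dilithio species 16 (not isolated)
Conditions: n-BuLi (2.2 equiv), THF, −78 °C; then 6, −78 °C; H2O
Reagents that add atoms: none
Why: After O-deprotonation a second directed ortho-metalation should take place at the remaining F/OMe-flanked C–H, and the aryllithium adds 1,2 to the aldehyde; the new carbinol centre forms without control and is erased in the next step.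

Step 11
Reactants: 17 diaryl carbinol (epimer mixture)
Product: 18 (S)-{2-fluoro-3-[2-hydroxy-3-(methoxymethoxy)-3-methylbutyl]-4,6-dimethoxyphenyl}[3-(methoxymethoxy)phenyl]methanone
Conditions: MnO2 (excess), CH2Cl2, rt
Reagents that add atoms: none
Why: MnO2 oxidation is selective for the doubly benzylic carbinol, so the aliphatic secondary alcohol needed as the nucleophile stays free.

Step 12
Reactants: 18 (S)-fluoro benzophenone with free C2 hydroxyl
Product: 21 (S)-{4,6-dimethoxy-2-[2-(methoxymethoxy)propan-2-yl]-2,3-dihydrobenzofuran-7-yl}[3-(methoxymethoxy)phenyl]methanone, via potassium alkoxide 19 (not isolated), via Meisenheimer adduct 20 (not isolated)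
Conditions: KN(SiMe3)2 (1.1 equiv), THF, −78 °C → rt
Reagents that add atoms: none
Why: KN(SiMe3)2 converts the free C2 hydroxyl into the potassium alkoxide, which adds to the fluorine-bearing C7a to give a cyclohexadienyl (Meisenheimer) anion whose charge is taken up by the ortho C7 ketone, and loss of fluoride restores ring A; the closest known reaction type is the intramolecular SNAr etherification of ortho-acyl fluoroarenes to dihydrobenzofurans and chromans. Ring B, the only ring made here, forms by 5-exo-trig addition of O1 to C7a. No new stereocentre is created and no bond to C2 is broken, so the (S) configuration set in step 3 is carried through unchanged. The step needs site selectivity between the two ortho carbons of C3a, namely C7a–F and C4–OMe (para to the ketone), and fluorine, which accelerates addition and leaves far better than methoxide, secures attack at C7a. It also needs the secondary and not the tertiary oxygen to act as nucleophile (dihydrofuran, not chroman), which is secured by capping the tertiary oxygen as a MOM acetal that cannot migrate to the adjacent alkoxide as a silyl group would under these basic conditions.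

Step 13
Reactants: 21 (S)-7-aroyl-4,6-dimethoxy-2,3-dihydrobenzofuran (bis-MOM)
Product: 22 (S)-[6-hydroxy-2-(2-hydroxypropan-2-yl)-4-methoxy-2,3-dihydrobenzofuran-7-yl](3-hydroxyphenyl)methanone
Conditions: BCl3, CH2Cl2, −78 → 0 °C; then H2O/THF, NaHCO3
Reagents that add atoms: none
Why: In this chelation-controlled Lewis acid ether cleavage boron bridges the C7 carbonyl and the C6 methoxy oxygen, so chloride should remove only that methyl group (the C4 methoxy cannot chelate) while both MOM acetals are cleaved in the same operation; low temperature spares the tertiary carbinol, whose ionisation is disfavoured by the β-oxygen O1.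

Step 14
Reactants: 22 (S)-triol
Product: 23 (S)-[6-hydroxy-2-(2-hydroxypropan-2-yl)-5-iodo-4-methoxy-2,3-dihydrobenzofuran-7-yl](3-hydroxyphenyl)methanone
Conditions: NIS (1.05 equiv), MeCN, 0 °C
Reagents that add atoms: N-iodosuccinimide, O=C1CCC(=O)N1I
Why: Electrophilic aromatic iodination should go to C5, the only free position of ring A, which is ortho to the C6 hydroxyl and the C4 methoxy and para to O1 and hence far more nucleophilic than the acyl-deactivated ring C phenol.

Step 15
Reactants: 23 (S)-iodo triol
Product: 24 3-{[(S)-6-acetoxy-2-(2-hydroxypropan-2-yl)-5-iodo-4-methoxy-2,3-dihydrobenzofuran-7-yl]carbonyl}phenyl acetate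
Conditions: Ac2O (2.2 equiv), Et3N, DMAP (cat.), CH2Cl2, 0 °C
Reagents that add atoms: acetic anhydride, CC(=O)OC(C)=O
Why: O-acetylation of both phenols removes the acidic protons before the organozinc coupling, and the hindered tertiary alcohol should not be acylated at 0 °C with a limited amount of anhydride.

Step 16
Reactants: 12 (S)-3-(iodomethyl)-2,6-dimethylhepta-1,6-diene; 24 iodo diacetate
Product: 26 3-({(S)-6-acetoxy-2-(2-hydroxypropan-2-yl)-4-methoxy-5-[(R)-5-methyl-2-(prop-1-en-2-yl)hex-5-en-1-yl]-2,3-dihydrobenzofuran-7-yl}carbonyl)phenyl acetate, via alkylzinc iodide 25 (not isolated)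
Conditions: 12 (2 equiv), Zn dust, LiCl, THF, 40 °C; then 24, Pd(OAc)2 (5 mol%), SPhos (10 mol%), THF, rt → 50 °C
Reagents that add atoms: none
Why: In this Negishi coupling LiCl-assisted zinc insertion gives a primary alkylzinc iodide that tolerates the ketone, the acetates and the tertiary hydroxyl, and the bulky biarylphosphine–palladium catalyst is suited to di-ortho-substituted aryl iodides, with reductive elimination outpacing β-hydride elimination; the side-chain centre β to zinc is not involved.

Step 17
Reactants: 26 coupled diacetate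
Product: 27 (S)-{6-hydroxy-2-(2-hydroxypropan-2-yl)-4-methoxy-5-[(R)-5-methyl-2-(prop-1-en-2-yl)hex-5-en-1-yl]-2,3-dihydrobenzofuran-7-yl}(3-hydroxyphenyl)methanone
Conditions: K2CO3, MeOH, 0 °C → rt
Reagents that add atoms: none
Why: Base-mediated methanolysis of the two aryl acetates is mild and non-acidic, so the two 1,1-disubstituted alkenes, the tertiary alcohol and both stereocentres should be safe, whereas acid would risk cyclisation of the C6 hydroxyl onto the isopropenyl group.

**Compound list**

1 | 2-methylbut-3-en-2-ol | C=CC(C)(C)O | starting material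
2 | 3-(methoxymethoxy)-3-methylbut-1-ene | C=CC(C)(C)OCOC | intermediate
3 | rac-2-[2-(methoxymethoxy)propan-2-yl]oxirane | COCOC(C)(C)C1CO1 | intermediate
4 | (S)-2-[2-(methoxymethoxy)propan-2-yl]oxirane | COCOC(C)(C)[C@@H]1CO1 | intermediate
5 | 3-hydroxybenzaldehyde | O=Cc1cccc(O)c1 | starting material
6 | 3-(methoxymethoxy)benzaldehyde | COCOc1cccc(C=O)c1 | intermediate
7 | (4R)-limonene 1,2-oxide [(4R)-1-methyl-4-(prop-1-en-2-yl)-7-oxabicyclo[4.1.0]heptane, cis/trans mixture at the epoxide] | CC12OC1C[C@@H](CC2)C(C)=C | starting material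
8 | (R)-6-oxo-3-(prop-1-en-2-yl)heptanal | O=CC[C@@H](CCC(C)=O)C(C)=C | intermediate
9 | (R)-6-oxo-3-(prop-1-en-2-yl)heptanoic acid | OC(=O)C[C@@H](CCC(C)=O)C(C)=C | intermediate
10 | (R)-6-methyl-3-(prop-1-en-2-yl)hept-6-enoic acid | OC(=O)C[C@@H](CCC(C)=C)C(C)=C | intermediate
11 | 2-thioxopyridin-1(2H)-yl (R)-6-methyl-3-(prop-1-en-2-yl)hept-6-enoate (Barton ester) | S=C1C=CC=CN1OC(=O)C[C@@H](CCC(C)=C)C(C)=C | intermediate
12 | (S)-3-(iodomethyl)-2,6-dimethylhepta-1,6-diene | IC[C@@H](CCC(C)=C)C(C)=C | intermediate
13 | 1-fluoro-3,5-dimethoxybenzene | COc1cc(F)cc(OC)c1 | starting material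
14 | (2-fluoro-4,6-dimethoxyphenyl)lithium | [Li]c1c(F)cc(OC)cc1OC | intermediate
15 | (S)-1-(2-fluoro-4,6-dimethoxyphenyl)-3-(methoxymethoxy)-3-methylbutan-2-ol | COCOC(C)(C)[C@@H](O)Cc1c(F)cc(OC)cc1OC | intermediate
16 | dilithio species of 15 (lithium alkoxide, aryllithium at the F/OMe-flanked carbon) | [Li]O[C@@H](Cc1c(F)c([Li])c(OC)cc1OC)C(C)(C)OCOC | intermediate
17 | (2S)-1-(2-fluoro-3-{hydroxy[3-(methoxymethoxy)phenyl]methyl}-4,6-dimethoxyphenyl)-3-(methoxymethoxy)-3-methylbutan-2-ol (carbinol epimers) | COCOc1cccc(C(O)c2c(F)c(C[C@H](O)C(C)(C)OCOC)c(OC)cc2OC)c1 | intermediate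
18 | (S)-{2-fluoro-3-[2-hydroxy-3-(methoxymethoxy)-3-methylbutyl]-4,6-dimethoxyphenyl}[3-(methoxymethoxy)phenyl]methanone | COCOc1cccc(C(=O)c2c(F)c(C[C@H](O)C(C)(C)OCOC)c(OC)cc2OC)c1 | intermediate
19 | potassium alkoxide of 18 | COCOc1cccc(C(=O)c2c(F)c(C[C@H]([O-])C(C)(C)OCOC)c(OC)cc2OC)c1.[K+] | intermediate
20 | potassium salt of the C7a fluoro σ-adduct (Meisenheimer anion, drawn as the C7 enolate; C7a configuration and enolate geometry undefined) | COCOc1cccc(c1)C([O-])=C1C(OC)=CC(OC)=C2C[C@@H](C(C)(C)OCOC)OC12F.[K+] | intermediate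
21 | (S)-{4,6-dimethoxy-2-[2-(methoxymethoxy)propan-2-yl]-2,3-dihydrobenzofuran-7-yl}[3-(methoxymethoxy)phenyl]methanone | COCOc1cccc(C(=O)c2c(OC)cc(OC)c3c2O[C@H](C(C)(C)OCOC)C3)c1 | intermediate
22 | (S)-[6-hydroxy-2-(2-hydroxypropan-2-yl)-4-methoxy-2,3-dihydrobenzofuran-7-yl](3-hydroxyphenyl)methanone | Oc1cccc(C(=O)c2c(O)cc(OC)c3c2O[C@H](C(C)(C)O)C3)c1 | intermediate
23 | (S)-[6-hydroxy-2-(2-hydroxypropan-2-yl)-5-iodo-4-methoxy-2,3-dihydrobenzofuran-7-yl](3-hydroxyphenyl)methanone | Oc1cccc(C(=O)c2c(O)c(I)c(OC)c3c2O[C@H](C(C)(C)O)C3)c1 | intermediate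
24 | 3-{[(S)-6-acetoxy-2-(2-hydroxypropan-2-yl)-5-iodo-4-methoxy-2,3-dihydrobenzofuran-7-yl]carbonyl}phenyl acetate | CC(=O)Oc1cccc(C(=O)c2c(OC(C)=O)c(I)c(OC)c3c2O[C@H](C(C)(C)O)C3)c1 | intermediate
25 | (S)-[5-methyl-2-(prop-1-en-2-yl)hex-5-en-1-yl]zinc iodide | I[Zn]C[C@@H](CCC(C)=C)C(C)=C | intermediate
26 | 3-({(S)-6-acetoxy-2-(2-hydroxypropan-2-yl)-4-methoxy-5-[(R)-5-methyl-2-(prop-1-en-2-yl)hex-5-en-1-yl]-2,3-dihydrobenzofuran-7-yl}carbonyl)phenyl acetate | CC(=O)Oc1cccc(C(=O)c2c(OC(C)=O)c(C[C@@H](CCC(C)=C)C(C)=C)c(OC)c3c2O[C@H](C(C)(C)O)C3)c1 | intermediate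
27 | (S)-{6-hydroxy-2-(2-hydroxypropan-2-yl)-4-methoxy-5-[(R)-5-methyl-2-(prop-1-en-2-yl)hex-5-en-1-yl]-2,3-dihydrobenzofuran-7-yl}(3-hydroxyphenyl)methanone | C=C(C)CC[C@H](Cc1c(O)c(C(=O)c2cccc(O)c2)c2c(c1OC)C[C@@H](C(C)(C)O)O2)C(=C)C | target

**Totals**

Total step count: 17.
Longest linear sequence: 12 steps (steps 1–3, then 9–17).

**Steps most likely to fail**

1. Step 12 (ring B closure). The C7 carbonyl, flanked by C6–OMe and C7a–F, may lie twisted out of the plane of ring A, so stabilisation of the σ-adduct is weak and closure is slow, leaving room for base-induced decomposition or attack at C4. The fallback closes ring B on a flatter activating group and builds the diaryl ketone afterwards. Setting out from 15, the dilithio species 16 is generated as in step 10 and quenched with DMF to give (S)-2-fluoro-3-[2-hydroxy-3-(methoxymethoxy)-3-methylbutyl]-4,6-dimethoxybenzaldehyde F1. Cs2CO3 in DMF at 60 °C should then effect SNAr ortho to the formyl group, which is small enough to stay coplanar with ring A, giving (S)-4,6-dimethoxy-2-[2-(methoxymethoxy)propan-2-yl]-2,3-dihydrobenzofuran-7-carbaldehyde F2. [3-(Methoxymethoxy)phenyl]magnesium bromide F3, prepared from commercial 1-bromo-3-(methoxymethoxy)benzene and Mg in THF, is added at −78 °C to give {(S)-4,6-dimethoxy-2-[2-(methoxymethoxy)propan-2-yl]-2,3-dihydrobenzofuran-7-yl}[3-(methoxymethoxy)phenyl]methanol F4, and MnO2 oxidation returns to the route at 21.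

2. Step 16 (sp3–sp2 coupling). Transmetalation of the β-branched alkylzinc to the di-ortho-substituted arylpalladium species may be slow, so that reduction of the aryl iodide, β-hydride elimination or protonation of the zinc reagent by the tertiary hydroxyl takes over. The fallback changes the nucleophile and the way it is made to a boron ate complex. Setting out from 12, iodine–lithium exchange (t-BuLi, Et2O/pentane, −78 °C) gives (S)-[5-methyl-2-(prop-1-en-2-yl)hex-5-en-1-yl]lithium F5, which is trapped with 9-methoxy-9-borabicyclo[3.3.1]nonane to give lithium B-methoxy-B-[(S)-5-methyl-2-(prop-1-en-2-yl)hex-5-en-1-yl]-9-borabicyclo[3.3.1]nonan-9-uide F6. B-alkyl Suzuki–Miyaura coupling of F6 with 24 (PdCl2(dppf), THF/DMF, rt → 50 °C, no added base) should give 26, where the route resumes.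

3. Step 9 (arene–epoxide union). The ortho-fluoroaryllithium may lose LiF to an aryne, or be tied up by BF3 before the epoxide is attacked, or the deprotonation may be incompletely regioselective. The fallback fixes the metal position by electrophilic bromination and uses a magnesium/copper nucleophile that needs no Lewis acid. Setting out from 13, NBS in MeCN should brominate para to one methoxy group and ortho to fluorine, giving 2-bromo-1-fluoro-3,5-dimethoxybenzene F7. Magnesium insertion (Mg turnings, LiCl, THF, 0 °C → rt) gives (2-fluoro-4,6-dimethoxyphenyl)magnesium bromide F8, which opens epoxide 4 at its CH2 terminus under CuI catalysis (10 mol%, THF, −30 → 0 °C) and returns to the route at 15.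

**Further compounds**

F1 | step 12 | (S)-2-fluoro-3-[2-hydroxy-3-(methoxymethoxy)-3-methylbutyl]-4,6-dimethoxybenzaldehyde | COCOC(C)(C)[C@@H](O)Cc1c(F)c(C=O)c(OC)cc1OC
F2 | step 12 | (S)-4,6-dimethoxy-2-[2-(methoxymethoxy)propan-2-yl]-2,3-dihydrobenzofuran-7-carbaldehyde | COCOC(C)(C)[C@@H]1Cc2c(OC)cc(OC)c(C=O)c2O1
F3 | step 12 | [3-(methoxymethoxy)phenyl]magnesium bromide | COCOc1cccc([Mg]Br)c1
F4 | step 12 | {(S)-4,6-dimethoxy-2-[2-(methoxymethoxy)propan-2-yl]-2,3-dihydrobenzofuran-7-yl}[3-(methoxymethoxy)phenyl]methanol (carbinol epimers) | COCOc1cccc(C(O)c2c(OC)cc(OC)c3c2O[C@H](C(C)(C)OCOC)C3)c1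
F5 | step 16 | (S)-[5-methyl-2-(prop-1-en-2-yl)hex-5-en-1-yl]lithium | [Li]C[C@@H](CCC(C)=C)C(C)=C
F6 | step 16 | lithium B-methoxy-B-[(S)-5-methyl-2-(prop-1-en-2-yl)hex-5-en-1-yl]-9-borabicyclo[3.3.1]nonan-9-uide | [Li+].CO[B-]1(C[C@@H](CCC(C)=C)C(C)=C)C2CCCC1CCC2
F7 | step 9 | 2-bromo-1-fluoro-3,5-dimethoxybenzene | COc1cc(F)c(Br)c(OC)c1
F8 | step 9 | (2-fluoro-4,6-dimethoxyphenyl)magnesium bromide | COc1cc(F)c([Mg]Br)c(OC)c1
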